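**Retrosynthetic overview**
1. The C6 side chain is disconnected last, at C6–C1'', by Suzuki coupling of a 5-hydroxy-6-iodoflavanone with an (E)-alkenylboronate that carries the (S)-methyl centre of (S)-citronellal (aldehyde → terminal alkyne → hydroboration). The two alkenes therefore never meet the carbenoid.
2. Feature on which the route rests: C2 of ring C bears one hydrogen, O1 and ring B. In the ring-opened form its C–H bond is the doubly activated benzylic C–H of an aryl benzyl ether, and C3 can be delivered as the carbene carbon of a diazoketone on C4.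
3. Ring C is the only ring formed (rings A and B are bought). C2–C3 is made by enantioselective dirhodium carbenoid 1,6 C–H insertion, which also sets C2.
4. The diazoketone comes from 2,4,6-trihydroxyacetophenone by detrifluoroacetylative diazo transfer, after O7 is silylated with TIPS, O5 with TBS, and O1 is etherified (Mitsunobu) with the bis-TIPS benzyl alcohol from 3,4-dihydroxybenzaldehyde. Only O5 carries TBS, so that it alone can be freed later to direct iodination to C6 without discriminating among four like silyl ethers.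

Key step: step 7

Assumption: the (S)-configured catalyst is taken to give the (2S)-flavanone; if the sense of induction proves opposite, the mirror-image catalyst Rh2(R-PTTL)4 is used in step 7 with no other change.

**Route**

Step 1
Reactants: 1 2,4,6-trihydroxyacetophenone (dried)
Product: 2 1-[2,6-dihydroxy-4-(triisopropylsilyloxy)phenyl]ethanone
Conditions: TIPSCl (1.05 equiv), imidazole (2.2 equiv), DMF, −10 °C → 0 °C
Reagents that add atoms: triisopropylsilyl chloride, CC(C)[Si](Cl)(C(C)C)C(C)C
Why: Base-mediated O-silylation should take the 4-hydroxyl first, since it is the most acidic hydroxyl and the only one not chelated to the acetyl oxygen, and TIPS is placed here because it must outlast the later removal of a TBS group.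

Step 2
Reactants: 2 1-[2,6-dihydroxy-4-(triisopropylsilyloxy)phenyl]ethanone
Product: 3 1-[2-(tert-butyldimethylsilyloxy)-6-hydroxy-4-(triisopropylsilyloxy)phenyl]ethanone
Conditions: TBSCl (1.1 equiv), imidazole (2.5 equiv), DMF, 0 °C → rt
Reagents that add atoms: tert-butyldimethylsilyl chloride, CC(C)(C)[Si](C)(C)Cl
Why: A second O-silylation should stop after one of the two equivalent ortho hydroxyls, because the last hydroxyl then sits in a strong hydrogen-bond chelate, and it puts the one small silyl group of the route on the future O5, where it offers the carbenoid no activated C–H bond.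

Step 3
Reactants: 4 3,4-dihydroxybenzaldehyde
Product: 5 3,4-bis(triisopropylsilyloxy)benzaldehyde
Conditions: TIPSCl (2.5 equiv), imidazole (5 equiv), DMAP (cat.), DMF, rt → 40 °C
Reagents that add atoms: triisopropylsilyl chloride, CC(C)[Si](Cl)(C(C)C)C(C)C
Why: Exhaustive O-silylation of the catechol gives base-robust TIPS ethers that keep ring B electron-rich for the insertion and keep the 4'-oxygen masked until the last step.

Step 4
Reactants: 5 3,4-bis(triisopropylsilyloxy)benzaldehyde
Product: 6 [3,4-bis(triisopropylsilyloxy)phenyl]methanol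
Conditions: NaBH4 (1.0 equiv), THF/MeOH (4:1), 0 °C
Reagents that add atoms: none
Why: Borohydride reduction of the aryl aldehyde is fast at 0 °C and does not touch aryl TIPS ethers.

Step 5
Reactants: 3 1-[2-(tert-butyldimethylsilyloxy)-6-hydroxy-4-(triisopropylsilyloxy)phenyl]ethanone; 6 [3,4-bis(triisopropylsilyloxy)phenyl]methanol
Product: 7 1-[2-[3,4-bis(triisopropylsilyloxy)benzyloxy]-6-(tert-butyldimethylsilyloxy)-4-(triisopropylsilyloxy)phenyl]ethanone
Conditions: PPh3 (1.3 equiv), DIAD (1.3 equiv), THF, 0 °C → rt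
Reagents that add atoms: none
Why: Mitsunobu etherification couples the chelated phenol, acidic enough as pronucleophile, with the primary benzylic alcohol under neutral conditions, whereas a carbonate-mediated benzylation would strip and scramble the aryl silyl ethers.

Step 6
Reactants: 7 1-[2-[3,4-bis(triisopropylsilyloxy)benzyloxy]-6-(tert-butyldimethylsilyloxy)-4-(triisopropylsilyloxy)phenyl]ethanone
Product: 9 1-[2-[3,4-bis(triisopropylsilyloxy)benzyloxy]-6-(tert-butyldimethylsilyloxy)-4-(triisopropylsilyloxy)phenyl]-2-diazoethanone, via trifluoroacetyl ketone 8 (not isolated)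
Conditions: LiN(SiMe3)2 (1.1 equiv), THF, −78 °C; CF3CO2CH2CF3 (1.2 equiv), −78 °C, then dilute aq HCl; crude 8: MsN3 (1.5 equiv), Et3N (1.5 equiv), H2O (1 equiv), MeCN, rt
Reagents that add atoms: methanesulfonyl azide, CS(=O)(=O)N=[N+]=[N-] (the two diazo nitrogens of 9); 2,2,2-trifluoroethyl trifluoroacetate, O=C(OCC(F)(F)F)C(F)(F)F (the trifluoroacetyl group of 8, lost again on diazo transfer)
Why: Detrifluoroacetylative diazo transfer, a Regitz-type transfer made possible by first Claisen-acylating the kinetic lithium enolate of the methyl ketone, should give the terminal diazoketone because the activated 1,3-diketone accepts the diazo group from the sulfonyl azide and then loses trifluoroacetyl as the sulfonamide, while the short enolate lifetime at −78 °C limits migration of the ortho TBS group.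

Step 7
Reactants: 9 1-[2-[3,4-bis(triisopropylsilyloxy)benzyloxy]-6-(tert-butyldimethylsilyloxy)-4-(triisopropylsilyloxy)phenyl]-2-diazoethanone
Product: 10 (2S)-5-(tert-butyldimethylsilyloxy)-7-(triisopropylsilyloxy)-2-[3,4-bis(triisopropylsilyloxy)phenyl]chroman-4-one
Conditions: Rh2(S-PTTL)4 (dirhodium tetrakis[N-phthaloyl-(S)-tert-leucinate], divalent rhodium, 2 mol%), CH2Cl2, 0 °C, slow addition of 9
Reagents that add atoms: none
Why: The dirhodium carboxylate should decompose the diazoketone with loss of N2 to an electrophilic rhodium carbenoid at C3, which inserts into the C2–H bond of the benzyl ether through a concerted, hydride-transfer-like three-centre transition state that forms C2–C3 and releases the catalyst. The closest known reaction type is the dirhodium carboxylate-catalysed intramolecular C–H insertion of ortho-alkoxyaryl diazoketones to 2-substituted chroman-4-ones. Ring C closes as a six-membered ring by 1,6-insertion (C3, C4, C4a, C8a, O1, C2), the only low-strain closure onto an activated C–H bond, since the fifth atom of that chain is oxygen. The new stereocentre C2 is set by the catalyst: the phthalimido and tert-butyl walls of the (S)-tert-leucinate ligands differentiate the two enantiotopic benzylic hydrogens, and the (2S)-product is the one expected (see assumption). The step needs chemoselectivity for C–H insertion over oxonium ylide formation at O1 with 1,2-benzyl shift, over carbene dimerisation and over reaction at the other oxygens; this is secured by the hydridic C2–H bond (activated by O1 and by the para-silyloxy ring B), by the low nucleophilicity of an aryl ether oxygen, by silyl ethers that carry no activated C–H bond near the carbene and shield their oxygens, by the absence of any alkene, and by slow addition of 9.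

Step 8
Reactants: 10 (2S)-5-(tert-butyldimethylsilyloxy)-7-(triisopropylsilyloxy)-2-[3,4-bis(triisopropylsilyloxy)phenyl]chroman-4-one
Product: 11 (2S)-5-hydroxy-7-(triisopropylsilyloxy)-2-[3,4-bis(triisopropylsilyloxy)phenyl]chroman-4-one
Conditions: Bu4NF (1.05 equiv), AcOH (1.2 equiv), THF, −20 °C → 0 °C
Reagents that add atoms: none
Why: Fluoride-mediated desilylation buffered with acetic acid should remove only the TBS ether, which is the least hindered silyl group and sits on the oxygen peri to the carbonyl (strain relief, hydrogen-bonded phenol as product), while the three bulkier aryl TIPS ethers react much more slowly at low temperature.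

Step 9
Reactants: 11 (2S)-5-hydroxy-7-(triisopropylsilyloxy)-2-[3,4-bis(triisopropylsilyloxy)phenyl]chroman-4-one
Product: 12 (2S)-5-hydroxy-6-iodo-7-(triisopropylsilyloxy)-2-[3,4-bis(triisopropylsilyloxy)phenyl]chroman-4-one
Conditions: BnMe3N ICl2 (1.05 equiv), NaHCO3 (3 equiv), CH2Cl2/MeOH (5:2), 0 °C → rt
Reagents that add atoms: benzyltrimethylammonium dichloroiodate, C[N+](C)(C)Cc1ccccc1.Cl[I-]Cl
Why: Electrophilic aromatic iodination with the dichloroiodate should go ortho to the chelated 5-hydroxyl at C6, as it does in 5-hydroxy-7-alkoxyflavonoids and 2-hydroxy-4,6-dialkoxyacetophenones, while C8 is screened by O1 and the 7-OTIPS group and ring B is far less activated.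

Step 10
Reactants: 13 (S)-citronellal [(3S)-3,7-dimethyloct-6-enal, high enantiomeric purity]
Product: 15 (3S)-3,7-dimethyloct-6-en-1-yne, via alkenyl nonaflate 14 (not isolated)
Conditions: C4F9SO2F (1.2 equiv), phosphazene base P2-Et (2.5 equiv), DMF, −20 °C → rt
Reagents that add atoms: nonafluorobutane-1-sulfonyl fluoride, O=S(=O)(F)C(F)(F)C(F)(F)C(F)(F)C(F)(F)F (the nonaflate group of 14 only, lost again on elimination)
Why: One-pot enol nonaflation of the aldehyde and base-induced elimination of the sulfonic acid from the alkenyl nonaflate (a known phosphazene-mediated aldehyde-to-terminal-alkyne conversion that keeps all ten carbons) should give the alkyne without touching the stereocentre, which is β to the carbonyl and becomes only a weakly acidic propargylic position.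

Step 11
Reactants: 15 (3S)-3,7-dimethyloct-6-en-1-yne
Product: 16 2-[(1E,3S)-3,7-dimethylocta-1,6-dien-1-yl]-4,4,5,5-tetramethyl-1,3,2-dioxaborolane
Conditions: pinacolborane (1.2 equiv), Cp2Zr(H)Cl (5 mol%), Et3N (10 mol%), neat, 60 °C
Reagents that add atoms: pinacolborane, B1OC(C)(C)C(C)(C)O1
Why: Zirconium-catalysed hydroboration of the terminal alkyne proceeds by syn addition with boron at the terminal carbon, giving the (E)-alkenylboronate, and the trisubstituted alkene does not react under these conditions.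

Step 12
Reactants: 12 (2S)-5-hydroxy-6-iodo-7-(triisopropylsilyloxy)-2-[3,4-bis(triisopropylsilyloxy)phenyl]chroman-4-one; 16 2-[(1E,3S)-3,7-dimethylocta-1,6-dien-1-yl]-4,4,5,5-tetramethyl-1,3,2-dioxaborolane
Product: 17 (2S)-6-[(1E,3S)-3,7-dimethylocta-1,6-dien-1-yl]-5-hydroxy-7-(triisopropylsilyloxy)-2-[3,4-bis(triisopropylsilyloxy)phenyl]chroman-4-one
Conditions: Pd(OAc)2 (5 mol%), SPhos (10 mol%), K3PO4 (3 equiv), THF/H2O (10:1), 40 °C
Reagents that add atoms: none
Why: Suzuki–Miyaura coupling transfers the alkenyl group with retention of the (E) geometry, the bulky electron-rich biarylphosphine enabling oxidative addition and transmetalation at the iodide flanked by two oxygens, while phosphate at 40 °C is mild enough to spare the 4'-OTIPS group and the C2 stereocentre.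

Step 13
Reactants: 17 (2S)-6-[(1E,3S)-3,7-dimethylocta-1,6-dien-1-yl]-5-hydroxy-7-(triisopropylsilyloxy)-2-[3,4-bis(triisopropylsilyloxy)phenyl]chroman-4-one
Product: 18 (2S)-2-(3,4-dihydroxyphenyl)-6-[(1E,3S)-3,7-dimethylocta-1,6-dien-1-yl]-5,7-dihydroxychroman-4-one (target, CNP0230070.1)
Conditions: Bu4NF (4 equiv), AcOH (5 equiv), THF, 0 °C → rt; pH 6 phosphate buffer work-up
Reagents that add atoms: none
Why: Fluoride cleaves the three aryl TIPS ethers, and the acetic acid buffer keeps the liberated phenols protonated, which prevents quinone-methide or retro-oxa-Michael opening of ring C and thus loss of the C2 configuration, and leaves both alkenes untouched.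

**Compound list**
1 | 2,4,6-trihydroxyacetophenone | CC(=O)c1c(O)cc(O)cc1O | starting material
2 | 1-[2,6-dihydroxy-4-(triisopropylsilyloxy)phenyl]ethanone | CC(=O)c1c(O)cc(O[Si](C(C)C)(C(C)C)C(C)C)cc1O | intermediate
3 | 1-[2-(tert-butyldimethylsilyloxy)-6-hydroxy-4-(triisopropylsilyloxy)phenyl]ethanone | CC(=O)c1c(O)cc(O[Si](C(C)C)(C(C)C)C(C)C)cc1O[Si](C)(C)C(C)(C)C | intermediate
4 | 3,4-dihydroxybenzaldehyde | O=Cc1ccc(O)c(O)c1 | starting material
5 | 3,4-bis(triisopropylsilyloxy)benzaldehyde | O=Cc1ccc(O[Si](C(C)C)(C(C)C)C(C)C)c(O[Si](C(C)C)(C(C)C)C(C)C)c1 | intermediate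
6 | [3,4-bis(triisopropylsilyloxy)phenyl]methanol | OCc1ccc(O[Si](C(C)C)(C(C)C)C(C)C)c(O[Si](C(C)C)(C(C)C)C(C)C)c1 | intermediate
7 | 1-[2-[3,4-bis(triisopropylsilyloxy)benzyloxy]-6-(tert-butyldimethylsilyloxy)-4-(triisopropylsilyloxy)phenyl]ethanone | CC(=O)c1c(OCc2ccc(O[Si](C(C)C)(C(C)C)C(C)C)c(O[Si](C(C)C)(C(C)C)C(C)C)c2)cc(O[Si](C(C)C)(C(C)C)C(C)C)cc1O[Si](C)(C)C(C)(C)C | intermediate
8 | 1-[2-[3,4-bis(triisopropylsilyloxy)benzyloxy]-6-(tert-butyldimethylsilyloxy)-4-(triisopropylsilyloxy)phenyl]-4,4,4-trifluorobutane-1,3-dione | O=C(CC(=O)C(F)(F)F)c1c(OCc2ccc(O[Si](C(C)C)(C(C)C)C(C)C)c(O[Si](C(C)C)(C(C)C)C(C)C)c2)cc(O[Si](C(C)C)(C(C)C)C(C)C)cc1O[Si](C)(C)C(C)(C)C | intermediate (not isolated)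
9 | 1-[2-[3,4-bis(triisopropylsilyloxy)benzyloxy]-6-(tert-butyldimethylsilyloxy)-4-(triisopropylsilyloxy)phenyl]-2-diazoethanone | [N-]=[N+]=CC(=O)c1c(OCc2ccc(O[Si](C(C)C)(C(C)C)C(C)C)c(O[Si](C(C)C)(C(C)C)C(C)C)c2)cc(O[Si](C(C)C)(C(C)C)C(C)C)cc1O[Si](C)(C)C(C)(C)C | intermediate
10 | (2S)-5-(tert-butyldimethylsilyloxy)-7-(triisopropylsilyloxy)-2-[3,4-bis(triisopropylsilyloxy)phenyl]chroman-4-one | O=C1C[C@@H](c2ccc(O[Si](C(C)C)(C(C)C)C(C)C)c(O[Si](C(C)C)(C(C)C)C(C)C)c2)Oc2cc(O[Si](C(C)C)(C(C)C)C(C)C)cc(O[Si](C)(C)C(C)(C)C)c21 | intermediate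
11 | (2S)-5-hydroxy-7-(triisopropylsilyloxy)-2-[3,4-bis(triisopropylsilyloxy)phenyl]chroman-4-one | O=C1C[C@@H](c2ccc(O[Si](C(C)C)(C(C)C)C(C)C)c(O[Si](C(C)C)(C(C)C)C(C)C)c2)Oc2cc(O[Si](C(C)C)(C(C)C)C(C)C)cc(O)c21 | intermediate
12 | (2S)-5-hydroxy-6-iodo-7-(triisopropylsilyloxy)-2-[3,4-bis(triisopropylsilyloxy)phenyl]chroman-4-one | O=C1C[C@@H](c2ccc(O[Si](C(C)C)(C(C)C)C(C)C)c(O[Si](C(C)C)(C(C)C)C(C)C)c2)Oc2cc(O[Si](C(C)C)(C(C)C)C(C)C)c(I)c(O)c21 | intermediate
13 | (S)-citronellal, (3S)-3,7-dimethyloct-6-enal | CC(C)=CCC[C@H](C)CC=O | starting material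
14 | (3S)-3,7-dimethylocta-1,6-dien-1-yl nonafluorobutane-1-sulfonate (E/Z mixture at C1=C2) | CC(C)=CCC[C@H](C)C=COS(=O)(=O)C(F)(F)C(F)(F)C(F)(F)C(F)(F)F | intermediate (not isolated)
15 | (3S)-3,7-dimethyloct-6-en-1-yne | CC(C)=CCC[C@H](C)C#C | intermediate
16 | 2-[(1E,3S)-3,7-dimethylocta-1,6-dien-1-yl]-4,4,5,5-tetramethyl-1,3,2-dioxaborolane | CC(C)=CCC[C@H](C)/C=C/B1OC(C)(C)C(C)(C)O1 | intermediate
17 | (2S)-6-[(1E,3S)-3,7-dimethylocta-1,6-dien-1-yl]-5-hydroxy-7-(triisopropylsilyloxy)-2-[3,4-bis(triisopropylsilyloxy)phenyl]chroman-4-one | CC(C)=CCC[C@H](C)/C=C/c1c(O[Si](C(C)C)(C(C)C)C(C)C)cc2c(c1O)C(=O)C[C@@H](c1ccc(O[Si](C(C)C)(C(C)C)C(C)C)c(O[Si](C(C)C)(C(C)C)C(C)C)c1)O2 | intermediate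
18 | (2S)-2-(3,4-dihydroxyphenyl)-6-[(1E,3S)-3,7-dimethylocta-1,6-dien-1-yl]-5,7-dihydroxychroman-4-one | CC(C)=CCC[C@H](C)/C=C/c1c(O)cc2c(c1O)C(=O)C[C@@H](c1ccc(O)c(O)c1)O2 | target

**Step count**
Total: 13 steps. Longest linear sequence: 9 steps (steps 1, 2, 5, 6, 7, 8, 9, 12, 13).

**Steps most likely to fail**

1. Step 7. The carbenoid may be diverted into attack on the ether oxygen O1 followed by 1,2-benzyl shift, or into dimerisation. Independently, the acceptor-only carbenoid may discriminate poorly between the two enantiotopic benzylic hydrogens. Fallback (sets out from 3 and 5, returns at 10): ring C is built by condensation and oxa-Michael closure, and C2 is secured by kinetic resolution.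
 - Amine-catalysed Claisen–Schmidt condensation of 3 with 5 (pyrrolidine, MeCN, 40 °C) should give the chalcone (E)-1-[2-(tert-butyldimethylsilyloxy)-6-hydroxy-4-(triisopropylsilyloxy)phenyl]-3-[3,4-bis(triisopropylsilyloxy)phenyl]prop-2-en-1-one F1.
 - Oxa-Michael closure (NaOAc, EtOH, 60 °C) should give the racemic flavanone rac-5-(tert-butyldimethylsilyloxy)-7-(triisopropylsilyloxy)-2-[3,4-bis(triisopropylsilyloxy)phenyl]chroman-4-one F2.
 - Kinetic resolution by asymmetric transfer hydrogenation (RhCl(Cp*)(TsDPEN), HCO2H/Et3N, EtOAc, rt, with the ligand enantiomer chosen so that the (2R)-ketone is reduced faster) should convert the unwanted half into the separable cis-alcohol (2R,4R)-5-(tert-butyldimethylsilyloxy)-7-(triisopropylsilyloxy)-2-[3,4-bis(triisopropylsilyloxy)phenyl]chroman-4-ol F3 and leave the (2S)-ketone, which is 10.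

2. Step 12. Oxidative addition and transmetalation may be slow at an iodide flanked by hydroxyl and silyloxy groups. Prolonged exposure to aqueous base may then strip silyl ethers, open ring C and erode the C2 configuration. Fallback (sets out from 15 and 12, returns at 17): a base-free Stille coupling.
 - Palladium-catalysed hydrostannation of 15 (Bu3SnH, PdCl2(PPh3)2, THF, 0 °C) should give tributyl[(1E,3S)-3,7-dimethylocta-1,6-dien-1-yl]stannane F4.
 - F4 is coupled with 12 under neutral conditions (Pd2(dba)3, AsPh3, CuI, NMP, rt) to give 17.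

3. Step 6. The lithium enolate may take over the neighbouring TBS group by O-to-O silyl migration, or C-trifluoroacetylation of the twisted, doubly ortho-substituted ketone may stay incomplete, so that diazo transfer has no activated substrate. Fallback (sets out from 7, returns at 9): no lithium enolate is formed.
 - Soft enolisation (Me3SiOTf, Et3N, CH2Cl2, 0 °C) should give the enol ether [1-[2-[3,4-bis(triisopropylsilyloxy)benzyloxy]-6-(tert-butyldimethylsilyloxy)-4-(triisopropylsilyloxy)phenyl]ethenyloxy]trimethylsilane F5.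
 - Bromination with NBS (THF, −78 °C) should give 2-bromo-1-[2-[3,4-bis(triisopropylsilyloxy)benzyloxy]-6-(tert-butyldimethylsilyloxy)-4-(triisopropylsilyloxy)phenyl]ethanone F6.
 - Treatment of F6 with N,N'-ditosylhydrazine and DBU (THF, 0 °C) converts the bromoketone into diazoketone 9.

**Further compounds**
F1 | step 7 | (E)-1-[2-(tert-butyldimethylsilyloxy)-6-hydroxy-4-(triisopropylsilyloxy)phenyl]-3-[3,4-bis(triisopropylsilyloxy)phenyl]prop-2-en-1-one | O=C(/C=C/c1ccc(O[Si](C(C)C)(C(C)C)C(C)C)c(O[Si](C(C)C)(C(C)C)C(C)C)c1)c1c(O)cc(O[Si](C(C)C)(C(C)C)C(C)C)cc1O[Si](C)(C)C(C)(C)C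
F2 | step 7 | rac-5-(tert-butyldimethylsilyloxy)-7-(triisopropylsilyloxy)-2-[3,4-bis(triisopropylsilyloxy)phenyl]chroman-4-one | O=C1CC(c2ccc(O[Si](C(C)C)(C(C)C)C(C)C)c(O[Si](C(C)C)(C(C)C)C(C)C)c2)Oc2cc(O[Si](C(C)C)(C(C)C)C(C)C)cc(O[Si](C)(C)C(C)(C)C)c21
F3 | step 7 | (2R,4R)-5-(tert-butyldimethylsilyloxy)-7-(triisopropylsilyloxy)-2-[3,4-bis(triisopropylsilyloxy)phenyl]chroman-4-ol | O[C@@H]1C[C@H](c2ccc(O[Si](C(C)C)(C(C)C)C(C)C)c(O[Si](C(C)C)(C(C)C)C(C)C)c2)Oc2cc(O[Si](C(C)C)(C(C)C)C(C)C)cc(O[Si](C)(C)C(C)(C)C)c21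
F4 | step 12 | tributyl[(1E,3S)-3,7-dimethylocta-1,6-dien-1-yl]stannane | CC(C)=CCC[C@H](C)/C=C/[Sn](CCCC)(CCCC)CCCC
F5 | step 6 | [1-[2-[3,4-bis(triisopropylsilyloxy)benzyloxy]-6-(tert-butyldimethylsilyloxy)-4-(triisopropylsilyloxy)phenyl]ethenyloxy]trimethylsilane | C=C(O[Si](C)(C)C)c1c(OCc2ccc(O[Si](C(C)C)(C(C)C)C(C)C)c(O[Si](C(C)C)(C(C)C)C(C)C)c2)cc(O[Si](C(C)C)(C(C)C)C(C)C)cc1O[Si](C)(C)C(C)(C)C
F6 | step 6 | 2-bromo-1-[2-[3,4-bis(triisopropylsilyloxy)benzyloxy]-6-(tert-butyldimethylsilyloxy)-4-(triisopropylsilyloxy)phenyl]ethanone | O=C(CBr)c1c(OCc2ccc(O[Si](C(C)C)(C(C)C)C(C)C)c(O[Si](C(C)C)(C(C)C)C(C)C)c2)cc(O[Si](C(C)C)(C(C)C)C(C)C)cc1O[Si](C)(C)C(C)(C)C
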